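**Strategy.** The route rests on disconnecting the C7–OH and C8–H bonds. The hydroxyl on C7 (the carbinol carbon on ring A, the 3,4,5-trimethoxyphenyl ring) and the hydrogen on C8 (the carbon carrying the methyl group and the ring B aryloxy oxygen) are seen as water added syn across a C7=C8 enol ether. A single enantioselective hydroboration–oxidation with a pinene-derived borane then creates both stereocentres at once. The E geometry dictates the relative configuration and the reagent the absolute one, while the hindered C8–O–aryl bond is already in place. The precursor is the E enol ether joining the ring A propenyl unit to 4-bromo-2,6-dimethoxyphenol, the bromine serving as a borane-inert placeholder for the allyl group.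

Key step: step 4

Assumption: the face preference of IpcBH2 towards 6 is taken to follow its behaviour with trisubstituted aryl alkenes, so the reagent from (−)-α-pinene is specified; ring A is entered as its iodide because electron-rich aryl bromides couple sluggishly with propyne at room temperature.

**Step 1**
Reactants: 1 5-iodo-1,2,3-trimethoxybenzene; 2 propyne
Product: 3 1,2,3-trimethoxy-5-(prop-1-yn-1-yl)benzene
Conditions: PdCl2(PPh3)2 (2 mol %), CuI (4 mol %), Et3N, THF, propyne (balloon), rt
Reagents that add atoms: none
Why: Sonogashira coupling, in which the aryl iodide adds oxidatively to zerovalent palladium at room temperature and the copper acetylide of propyne transmetallates, so the electron-rich ring is alkynylated without forcing conditions.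

**Step 2**
Reactants: 3 1,2,3-trimethoxy-5-(prop-1-yn-1-yl)benzene
Product: 4 (Z)-4,4,5,5-tetramethyl-2-[1-(3,4,5-trimethoxyphenyl)prop-1-en-2-yl]-1,3,2-dioxaborolane (ring A cis to the methyl group)
Conditions: B2pin2 (1.1 equiv), CuCl (5 mol %), NaOt-Bu (10 mol %), P(p-tol)3 (6 mol %), MeOH (2 equiv), THF, rt
Reagents that add atoms: bis(pinacolato)diboron, CC1(C)OB(OC1(C)C)B1OC(C)(C)C(C)(C)O1
Why: Copper-catalysed formal hydroboration (syn borylcupration, then protonation), in which Cu–Bpin adds with copper at the aryl-bearing C7 and boron at the methyl-bearing C8 and methanol cleaves the C–Cu bond with retention, which places ring A cis to methyl (Z only because carbon outranks boron).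

**Step 3**
Reactants: 4 (Z)-alkenyl pinacol boronate (1.5 equiv); 5 4-bromo-2,6-dimethoxyphenol
Product: 6 (E)-5-bromo-1,3-dimethoxy-2-{[1-(3,4,5-trimethoxyphenyl)prop-1-en-2-yl]oxy}benzene
Conditions: Cu(OAc)2 (2 equiv), pyridine (5 equiv), 4 Å MS, CH2Cl2, dry air, rt
Reagents that add atoms: none
Why: Chan–Lam oxidative C–O coupling, in which the alkenyl group passes from boron to divalent copper and the aryl alkenyl ether forms by reductive elimination from a trivalent copper phenoxide with retention of alkene geometry, the aryl bromide being inert to copper at room temperature (descriptor E only because oxygen now outranks methyl).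

**Step 4**
Reactants: 6 (E)-5-bromo-1,3-dimethoxy-2-{[1-(3,4,5-trimethoxyphenyl)prop-1-en-2-yl]oxy}benzene
Product: 8 (1R,2R)-2-(4-bromo-2,6-dimethoxyphenoxy)-1-(3,4,5-trimethoxyphenyl)propan-1-ol, via alkyl(isopinocampheyl)borane 7 (not isolated)
Conditions: IpcBH2 from (−)-α-pinene (1.5 equiv; freed from TMEDA·2IpcBH2 with BF3·OEt2, 1.9 equiv per TMEDA, filtered), THF, −25 → 0 °C; then NaBO3·4H2O, THF/H2O, 0 °C → rt
Reagents that add atoms: monoisopinocampheylborane from (−)-α-pinene, C[C@@H]1[C@@H]([BH2])C[C@H]2C[C@@H]1C2(C)C (boron and isopinocampheyl group of 7; its hydrogen ends at C8 of 8); sodium perborate, [Na+].[O-]OB=O (hydroxyl oxygen of 8)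
Why: Proposed new method: the B–H bond of IpcBH2 should add across C7=C8 through a concerted four-centre syn transition state, boron bonding to C7 (benzylic, β to the enol ether oxygen and the only alkene carbon bearing hydrogen) and hydride to C8, and perborate then converts C7–B into C7–OH with retention by 1,2-migration of carbon from boron to oxygen. The closest known reaction types are the asymmetric hydroboration–oxidation of trisubstituted aryl alkenes with IpcBH2 and of cyclic enol ethers with isopinocampheylboranes; an acyclic trisubstituted aryl enol ether has not served as substrate. No ring is closed. C7 and C8 are set together: their relative configuration is controlled by the substrate, since syn delivery of H and B to the E alkene (ring A cis to methyl) and retentive oxidation can only give the (7R,8R)/(7S,8S) pair, and their absolute configuration by the isopinocampheyl group on boron, the reagent from (−)-α-pinene being expected, by analogy with trisubstituted aryl alkenes, to add to the face that leads to (7R,8R). The step needs regioselectivity, secured by oxygen lone-pair polarisation of the double bond towards C7 together with the full substitution of C8, and face selectivity, which the chiral borane must supply; chemoselectivity is secured by the bromine on ring B, which is inert to boranes where an allyl group would not be. β-Elimination of the aryloxy group from 7 is countered by excluding free BF3, keeping the temperature at or below 0 °C and oxidising with mildly basic NaBO3.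

**Step 5**
Reactants: 8 (1R,2R)-2-(4-bromo-2,6-dimethoxyphenoxy)-1-(3,4,5-trimethoxyphenyl)propan-1-ol; 9 allyltributylstannane (1.5 equiv)
Product: 10 (1R,2R)-2-[2,6-dimethoxy-4-(prop-2-en-1-yl)phenoxy]-1-(3,4,5-trimethoxyphenyl)propan-1-ol
Conditions: Pd(PPh3)4 (5 mol %), toluene (degassed), 100 °C
Reagents that add atoms: none
Why: Stille cross-coupling, in which the unhindered aryl bromide adds oxidatively to zerovalent palladium, the allyl group is transferred from tin and reductive elimination forms the aryl–allyl bond under neutral conditions that leave the free alcohol, the aryl alkyl ether and both stereocentres untouched.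

**Compound list**
1 | 5-iodo-1,2,3-trimethoxybenzene | COc1cc(I)cc(OC)c1OC | starting material
2 | propyne | CC#C | starting material
3 | 1,2,3-trimethoxy-5-(prop-1-yn-1-yl)benzene | CC#Cc1cc(OC)c(OC)c(OC)c1 | intermediate
4 | (Z)-4,4,5,5-tetramethyl-2-[1-(3,4,5-trimethoxyphenyl)prop-1-en-2-yl]-1,3,2-dioxaborolane | COc1cc(/C=C(\C)B2OC(C)(C)C(C)(C)O2)cc(OC)c1OC | intermediate
5 | 4-bromo-2,6-dimethoxyphenol | COc1cc(Br)cc(OC)c1O | starting material
6 | (E)-5-bromo-1,3-dimethoxy-2-{[1-(3,4,5-trimethoxyphenyl)prop-1-en-2-yl]oxy}benzene | COc1cc(/C=C(\C)Oc2c(OC)cc(Br)cc2OC)cc(OC)c1OC | intermediate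
7 | [(1R,2R)-2-(4-bromo-2,6-dimethoxyphenoxy)-1-(3,4,5-trimethoxyphenyl)propyl](isopinocampheyl)borane, isopinocampheyl group from (−)-α-pinene | C[C@@H]1[C@@H]([BH][C@H](c3cc(OC)c(OC)c(OC)c3)[C@@H](C)Oc3c(OC)cc(Br)cc3OC)C[C@H]2C[C@@H]1C2(C)C | intermediate
8 | (1R,2R)-2-(4-bromo-2,6-dimethoxyphenoxy)-1-(3,4,5-trimethoxyphenyl)propan-1-ol | COc1cc(Br)cc(OC)c1O[C@H](C)[C@H](O)c2cc(OC)c(OC)c(OC)c2 | intermediate
9 | allyltributylstannane | C=CC[Sn](CCCC)(CCCC)CCCC | starting material
10 | (1R,2R)-2-[2,6-dimethoxy-4-(prop-2-en-1-yl)phenoxy]-1-(3,4,5-trimethoxyphenyl)propan-1-ol | C=CCc1cc(OC)c(O[C@H](C)[C@H](O)c2cc(OC)c(OC)c(OC)c2)c(OC)c1 | target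

**Step count.** Total: 5 steps. Longest linear sequence: 5 steps (1 → 3 → 4 → 6 → 8 → 10).

**Steps most likely to fail**

1. Step 4 (hydroboration–oxidation). The aryloxy group may be lost by β-elimination from the organoborane before or during oxidation. The borane may discriminate poorly between the two faces of this untested substrate class. Addition to the hindered, conjugated double bond may be too slow at low temperature. The fallback uses known chemistry, with C8 taken from the chiral pool and C7 set by a Felkin–Anh reduction. It sets out from phenol 5 and returns at 8.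
   - Mitsunobu etherification of 5 with ethyl (S)-lactate (PPh3, DIAD, THF, 0 °C → rt) should give, with inversion, ethyl (R)-2-(4-bromo-2,6-dimethoxyphenoxy)propanoate F1.
   - MeNH(OMe)·HCl and i-PrMgCl (THF, −20 °C) should convert it into (R)-2-(4-bromo-2,6-dimethoxyphenoxy)-N-methoxy-N-methylpropanamide F2.
   - Commercial 3,4,5-trimethoxyphenylmagnesium bromide (THF, 0 °C) should give (R)-2-(4-bromo-2,6-dimethoxyphenoxy)-1-(3,4,5-trimethoxyphenyl)propan-1-one F3.
   - Reduction with the bulky, non-chelating LiBH(s-Bu)3 (THF, −78 °C) should favour the syn (7R,8R) alcohol through a polar Felkin–Anh transition state, with the aryloxy group anti to the incoming hydride. Any anti isomer would be removed by chromatography, and the route is rejoined at 8.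

2. Step 3 (Chan–Lam coupling). Transmetallation from the pinacol boronate and C–O bond formation at the di-ortho-substituted phenol may be slow. Protodeboronation, alkenyl homocoupling or oxidation of the electron-rich phenol would then compete. The enol ether may also hydrolyse on acidic silica. The fallback reverses the polarity of the partners; it sets out from boronate 4 and returns at 6.
   - Formation of the hydroxyborate with aqueous NaOH followed by I2 (THF, 0 °C) should effect iododeboronation with retention and give (E)-5-(2-iodoprop-1-en-1-yl)-1,2,3-trimethoxybenzene F4.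
   - Ullmann-type vinylation of phenol 5 with F4 (CuI, N,N-dimethylglycine, Cs2CO3, dioxane, 60 °C) should give 6 with retention of geometry. The vinyl iodide is expected to react well before the aryl bromide.

3. Step 5 (Stille allylation). The allyl double bond may migrate into conjugation with ring B through palladium hydride species at 100 °C. Oxidative addition of the electron-rich bromide may be sluggish, which would lead to protodebromination. The fallback exchanges the roles of the partners; it sets out from 8 and returns at 10.
   - Miyaura borylation (B2pin2, PdCl2(dppf), KOAc, dioxane, 80 °C) should give (1R,2R)-2-[2,6-dimethoxy-4-(4,4,5,5-tetramethyl-1,3,2-dioxaborolan-2-yl)phenoxy]-1-(3,4,5-trimethoxyphenyl)propan-1-ol F5.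
   - Suzuki–Miyaura-type coupling of F5 with allyl bromide (Pd(PPh3)4, K2CO3, THF/H2O, 60 °C) should give 10 at a lower temperature.

**Further compounds**
F1 | step 4 | ethyl (R)-2-(4-bromo-2,6-dimethoxyphenoxy)propanoate | COc1cc(Br)cc(OC)c1O[C@H](C)C(=O)OCC
F2 | step 4 | (R)-2-(4-bromo-2,6-dimethoxyphenoxy)-N-methoxy-N-methylpropanamide | COc1cc(Br)cc(OC)c1O[C@H](C)C(=O)N(C)OC
F3 | step 4 | (R)-2-(4-bromo-2,6-dimethoxyphenoxy)-1-(3,4,5-trimethoxyphenyl)propan-1-one | COc1cc(Br)cc(OC)c1O[C@H](C)C(=O)c2cc(OC)c(OC)c(OC)c2
F4 | step 3 | (E)-5-(2-iodoprop-1-en-1-yl)-1,2,3-trimethoxybenzene | COc1cc(/C=C(\C)I)cc(OC)c1OC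
F5 | step 5 | (1R,2R)-2-[2,6-dimethoxy-4-(4,4,5,5-tetramethyl-1,3,2-dioxaborolan-2-yl)phenoxy]-1-(3,4,5-trimethoxyphenyl)propan-1-ol | COc1cc(B2OC(C)(C)C(C)(C)O2)cc(OC)c1O[C@H](C)[C@H](O)c3cc(OC)c(OC)c(OC)c3
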